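Everything rests on opening the furan-3(2H)-one ring (O, C3, C2, C1, C10) at O–C3 and returning the C10 methyl group (C14) to C1, which uncovers a 2-hydroxy-2-alkynyl ketone that biacetyl can supply. The feature exploited is quaternary C10, which holds C14 and the ring oxygen right beside the C1 ketone. In one operation AuCl3 closes the furanone ring, makes O–C3 and C10–C14, and passes the C1 configuration on to C10. The precursor is an acyclic (S)-tertiary propargylic alcohol: its alkyne carries the silyl-protected C4–C6/C15 enediol, its ketone side carries the C8 isovalerate and the C7=C11 acrylate; the ten-membered ring is closed later at C6–C7.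

Key step: step 12

Remark on numbering: germacrane numbering is used throughout (C1 ketone, C2=C3 of the furanone, C4=C5, C6 lactone carbinol, C7, C8 ester carbinol, C9, quaternary C10, C11–C13 methylene lactone, C14 methyl, C15 hydroxymethyl).
Remark on the precursor design: the oxygens on C6 (cis to the alkyne) and C15 are carried as bulky silyl ethers and the oxidatively removable PMB group sits on remote C13, so that the ketone oxygen is the only competent nucleophile for the activated alkyne; the tertiary C1 hydroxyl is masked (TMS) only for the aldol and the acylation.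
Assumption: (−)-Ipc2BCl in step 10 is taken to direct re-face attack on the aldehyde; should the sense prove opposite, the enantiomeric reagent is used.

Step 1
Reactants: 1 2-butyne-1,4-diol
Product: 2 4-[(tert-butyldiphenylsilyl)oxy]but-2-yn-1-ol
Conditions: TBDPSCl (1 equiv), imidazole, 1 (3 equiv), DMF, 0 °C to rt
Reagents that add atoms: tert-butyl(chloro)diphenylsilane (TBDPSCl), CC(C)(C)[Si](Cl)(c1ccccc1)c1ccccc1
Why: Statistical monosilylation (silyl ether formation) of a symmetrical diol used in excess, so that the future C15 oxygen is capped with a robust silyl group and the other hydroxyl stays free to direct the next step.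

Step 2
Reactants: 2 4-[(tert-butyldiphenylsilyl)oxy]but-2-yn-1-ol
Product: 4 (2Z)-4-[(tert-butyldiphenylsilyl)oxy]-3-iodobut-2-en-1-ol, via cyclic alkenylalanate 3 (not isolated)
Conditions: NaAlH2(OCH2CH2OMe)2, THF, 0 °C; then I2, THF, −78 to 0 °C
Reagents that add atoms: iodine, II
Why: Hydroxyl-directed trans-hydroalumination of the propargylic alcohol places aluminium on C3 of the butene, cis to the carbinol, and iodinolysis with retention gives the (Z)-vinyl iodide, which fixes the geometry of the future C4=C5 bond.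

Step 3
Reactants: 4 (2Z)-4-[(tert-butyldiphenylsilyl)oxy]-3-iodobut-2-en-1-ol
Product: 5 (2Z)-1-[(tert-butyldimethylsilyl)oxy]-4-[(tert-butyldiphenylsilyl)oxy]-3-iodobut-2-ene
Conditions: TBSCl, imidazole, CH2Cl2, 0 °C to rt
Reagents that add atoms: tert-butyl(chloro)dimethylsilane (TBSCl), CC(C)(C)[Si](C)(C)Cl
Why: Standard silylation of the primary allylic alcohol (the future C6 oxygen) with a silyl group that can later be removed in the presence of TBDPS.

Step 4
Reactants: 6 2,3-butanedione (biacetyl, in excess); 7 trimethylsilylacetylene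
Product: 8 (3S)-3-hydroxy-3-methyl-5-(trimethylsilyl)pent-4-yn-2-one
Conditions: Zn(OTf)2 (20 mol %), threo-2-(dimethylamino)-3-[(tert-butyldimethylsilyl)oxy]-1-(4-nitrophenyl)propan-1-ol (22 mol %, used as whichever enantiomer delivers the (S)-carbinol), Et3N (30 mol %), toluene, rt to 50 °C
Reagents that add atoms: none
Why: Proposed new method: the zinc acetylide formed from 7 with Zn(OTf)2/Et3N adds to one carbonyl of the zinc-chelated diketone inside the chiral amino-alkoxide complex, the second carbonyl playing the chelating role that the ester plays in α-keto esters, so that the reacting C=O is differentiated as methyl versus chelate arm and C1 is set as (S); the symmetry of 6 removes any regiochemical question and the hindered, chelated mono-adduct should resist a second addition; the closest known reaction type is the zinc/amino alcohol-mediated enantioselective alkynylation of α-keto esters.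

Step 5
Reactants: 8 (3S)-3-hydroxy-3-methyl-5-(trimethylsilyl)pent-4-yn-2-one
Product: 9 (3S)-3-hydroxy-3-methylpent-4-yn-2-one
Conditions: K2CO3 (cat.), MeOH, 0 °C (product handled as a concentrated solution)
Reagents that add atoms: none
Why: Base-catalysed methanolytic protodesilylation of an alkynylsilane, mild enough to leave the α-hydroxy ketone untouched.

Step 6
Reactants: 5 (2Z)-1-[(tert-butyldimethylsilyl)oxy]-4-[(tert-butyldiphenylsilyl)oxy]-3-iodobut-2-ene; 9 (3S)-3-hydroxy-3-methylpent-4-yn-2-one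
Product: 10 (3S,6E)-8-[(tert-butyldimethylsilyl)oxy]-6-{[(tert-butyldiphenylsilyl)oxy]methyl}-3-hydroxy-3-methyloct-6-en-4-yn-2-one (alkyne and CH2OTBS cis on the alkene)
Conditions: Pd(PPh3)2Cl2 (cat.), CuI (cat.), Et3N, THF, rt
Reagents that add atoms: none
Why: Sonogashira coupling of a vinyl iodide with a terminal alkyne, which proceeds with retention of the alkene geometry and tolerates the free tertiary alcohol and the ketone.

Step 7
Reactants: 10 (3S,6E)-8-[(tert-butyldimethylsilyl)oxy]-6-{[(tert-butyldiphenylsilyl)oxy]methyl}-3-hydroxy-3-methyloct-6-en-4-yn-2-one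
Product: 11 (3S,6E)-8-[(tert-butyldimethylsilyl)oxy]-6-{[(tert-butyldiphenylsilyl)oxy]methyl}-3-methyl-3-[(trimethylsilyl)oxy]oct-6-en-4-yn-2-one
Conditions: N-(trimethylsilyl)imidazole, CH2Cl2, rt
Reagents that add atoms: N-(trimethylsilyl)imidazole, C[Si](C)(C)n1ccnc1
Why: Silylation of the hindered tertiary alcohol with a silyl-imidazole donor, so that the boron reagent of step 10 meets only the methyl ketone.

Step 8
Reactants: 12 4-methoxybenzyl alcohol; 13 methyl 2-(dimethoxyphosphoryl)acrylate; 14 2,2-dimethoxyacetaldehyde (anhydrous)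
Product: 16 methyl (2E)-4,4-dimethoxy-2-{[(4-methoxybenzyl)oxy]methyl}but-2-enoate, via phosphonate carbanion sodium salt 15 (not isolated)
Conditions: NaH, THF, 0 °C; then 14, −78 °C to rt
Reagents that add atoms: none
Why: Tandem oxa-Michael addition/Horner–Wadsworth–Emmons olefination, in which the alkoxide of 12 adds to the phosphonoacrylate and the phosphonate carbanion so formed olefinates the aldehyde, α-substituted phosphonoacetates favouring the alkene with the new substituent trans to the ester, here (E).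

Step 9
Reactants: 16 methyl (2E)-4,4-dimethoxy-2-{[(4-methoxybenzyl)oxy]methyl}but-2-enoate
Product: 17 methyl (2E)-2-{[(4-methoxybenzyl)oxy]methyl}-4-oxobut-2-enoate
Conditions: Amberlyst-15, acetone/H2O, rt
Reagents that add atoms: water, O
Why: Acid-catalysed acetal hydrolysis that leaves the PMB ether and the ester intact, the acidic medium also letting any cis-enal relax to the more stable (E)-isomer with the aldehyde trans to the ester.

Step 10
Reactants: 11 (3S,6E)-8-[(tert-butyldimethylsilyl)oxy]-6-{[(tert-butyldiphenylsilyl)oxy]methyl}-3-methyl-3-[(trimethylsilyl)oxy]oct-6-en-4-yn-2-one; 17 methyl (2E)-2-{[(4-methoxybenzyl)oxy]methyl}-4-oxobut-2-enoate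
Product: 19 methyl (2E,4R,7S,10E)-12-[(tert-butyldimethylsilyl)oxy]-10-{[(tert-butyldiphenylsilyl)oxy]methyl}-4-hydroxy-2-{[(4-methoxybenzyl)oxy]methyl}-7-methyl-6-oxo-7-[(trimethylsilyl)oxy]dodeca-2,10-dien-8-ynoate, via diisopinocampheylboron enolate 18 (not isolated)
Conditions: (−)-Ipc2BCl, Et3N, Et2O, −78 to 0 °C; then 17, −78 to −20 °C; H2O2, pH 7 buffer, MeOH, 0 °C
Reagents that add atoms: none
Why: Diisopinocampheylboron-mediated aldol addition of a methyl ketone, in which only the C9 methyl can be enolised, the closed boron transition state ensures 1,2-addition to the enal, the chiral ligands on boron direct attack to the re face of the aldehyde and so set C8 as (R), and the minor C8 epimer is a diastereomer removable by chromatography.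

Step 11
Reactants: 19 methyl (2E,4R,7S,10E)-12-[(tert-butyldimethylsilyl)oxy]-10-{[(tert-butyldiphenylsilyl)oxy]methyl}-4-hydroxy-2-{[(4-methoxybenzyl)oxy]methyl}-7-methyl-6-oxo-7-[(trimethylsilyl)oxy]dodeca-2,10-dien-8-ynoate
Product: 21 methyl (2E,4R,7S,10E)-12-[(tert-butyldimethylsilyl)oxy]-10-{[(tert-butyldiphenylsilyl)oxy]methyl}-7-hydroxy-2-{[(4-methoxybenzyl)oxy]methyl}-7-methyl-4-[(3-methylbutanoyl)oxy]-6-oxododeca-2,10-dien-8-ynoate (the cyclisation precursor), via TMS ether isovalerate 20 (not isolated)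
Conditions: (i-BuCO)2O, DMAP (cat.), pyridine, CH2Cl2, 0 °C; then citric acid, MeOH, rt
Reagents that add atoms: 3-methylbutanoic anhydride, CC(C)CC(=O)OC(=O)CC(C)C
Why: DMAP-catalysed acylation of the secondary C8 alcohol under cold, weakly basic conditions that avoid β-elimination, followed in the same flask by mild acid methanolysis of the tertiary TMS ether, which is far more labile than the primary TBS, TBDPS and PMB ethers.

Step 12
Reactants: 21 methyl (2E,4R,7S,10E)-12-[(tert-butyldimethylsilyl)oxy]-10-{[(tert-butyldiphenylsilyl)oxy]methyl}-7-hydroxy-2-{[(4-methoxybenzyl)oxy]methyl}-7-methyl-4-[(3-methylbutanoyl)oxy]-6-oxododeca-2,10-dien-8-ynoate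
Product: 22 methyl (2E,4R)-5-[(2S)-5-{(2Z)-4-[(tert-butyldimethylsilyl)oxy]-1-[(tert-butyldiphenylsilyl)oxy]but-2-en-2-yl}-2-methyl-3-oxo-2,3-dihydrofuran-2-yl]-2-{[(4-methoxybenzyl)oxy]methyl}-4-[(3-methylbutanoyl)oxy]pent-2-enoate (the 2,2,5-trisubstituted furan-3(2H)-one seco-compound)
Conditions: AuCl3 (5 mol %), CH2Cl2, rt
Reagents that add atoms: none
Why: AuCl3 (trivalent gold) binds the C2≡C3 triple bond and the ketone oxygen on C10 adds to C3, giving a cyclic oxocarbenium ion that carries gold on C2. The methyl group on C1 then migrates to cationic C10 while the C1 hydroxyl collapses to the ketone (a semipinacol-type 1,2-shift), and protodeauration at C2 releases the furan-3(2H)-one and the catalyst. The closest known reaction type is the gold- or platinum-catalysed heterocyclisation with 1,2-alkyl shift of 2-hydroxy-2-alkynyl ketones. The furanone ring closes in the 5-endo-dig mode. The new stereocentre C10 is controlled by the C1 carbinol configuration, because the shift is suprafacial across the planar five-membered cation, so (S) at C1 gives (S) at C10. The step needs chemoselectivity for the ketone oxygen and a single migrating group: the C6 and C15 oxygens are bulky silyl ethers, the PMB ether sits on remote C13, the C8 oxygen is acylated, and methyl is the only substituent on C1 free to migrate.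

Step 13
Reactants: 22 methyl (2E,4R)-5-[(2S)-5-{(2Z)-4-[(tert-butyldimethylsilyl)oxy]-1-[(tert-butyldiphenylsilyl)oxy]but-2-en-2-yl}-2-methyl-3-oxo-2,3-dihydrofuran-2-yl]-2-{[(4-methoxybenzyl)oxy]methyl}-4-[(3-methylbutanoyl)oxy]pent-2-enoate
Product: 23 the C13 alcohol, methyl (2E,4R)-5-[(2S)-5-{(2Z)-4-[(tert-butyldimethylsilyl)oxy]-1-[(tert-butyldiphenylsilyl)oxy]but-2-en-2-yl}-2-methyl-3-oxo-2,3-dihydrofuran-2-yl]-2-(hydroxymethyl)-4-[(3-methylbutanoyl)oxy]pent-2-enoate
Conditions: DDQ, CH2Cl2/pH 7 buffer, 0 °C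
Reagents that add atoms: none
Why: Oxidative cleavage of the PMB ether with DDQ (through the benzylic oxocarbenium ion), which leaves the silyl ethers, the esters and the furanone untouched.

Step 14
Reactants: 23 the C13 alcohol
Product: 24 the C13 bromide, methyl (2Z,4R)-2-(bromomethyl)-5-[(2S)-5-{(2Z)-4-[(tert-butyldimethylsilyl)oxy]-1-[(tert-butyldiphenylsilyl)oxy]but-2-en-2-yl}-2-methyl-3-oxo-2,3-dihydrofuran-2-yl]-4-[(3-methylbutanoyl)oxy]pent-2-enoate
Conditions: CBr4, PPh3, CH2Cl2, 0 °C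
Reagents that add atoms: carbon tetrabromide, BrC(Br)(Br)Br
Why: Appel bromination of the primary allylic alcohol under neutral conditions, giving the 2-(bromomethyl)acrylate needed for ring closure.

Step 15
Reactants: 24 the C13 bromide
Product: 25 the C6 alcohol, methyl (2Z,4R)-2-(bromomethyl)-5-[(2S)-5-{(2Z)-1-[(tert-butyldiphenylsilyl)oxy]-4-hydroxybut-2-en-2-yl}-2-methyl-3-oxo-2,3-dihydrofuran-2-yl]-4-[(3-methylbutanoyl)oxy]pent-2-enoate
Conditions: HF (48 % aq.), MeCN, 0 °C
Reagents that add atoms: none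
Why: Acid-mediated desilylation that discriminates the primary TBS ether from the much more stable TBDPS ether and is not nucleophilic enough to displace the allylic bromide.

Step 16
Reactants: 25 the C6 alcohol
Product: 26 the C6 aldehyde, methyl (2Z,4R)-2-(bromomethyl)-5-[(2S)-5-{(2Z)-1-[(tert-butyldiphenylsilyl)oxy]-4-oxobut-2-en-2-yl}-2-methyl-3-oxo-2,3-dihydrofuran-2-yl]-4-[(3-methylbutanoyl)oxy]pent-2-enoate
Conditions: Dess–Martin periodinane, NaHCO3, CH2Cl2, 0 °C to rt
Reagents that add atoms: none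
Why: Dess–Martin oxidation of the allylic alcohol under buffered, non-basic conditions, which should preserve the (Z)-geometry of the C4=C5 bond and the allylic bromide.

Step 17
Reactants: 26 the C6 aldehyde
Product: 28 (4Z,6R,7R,8R,10S)-15-[(tert-butyldiphenylsilyl)oxy]-8-[(3-methylbutanoyl)oxy]-1-oxo-3,10-epoxygermacra-2,4,11(13)-trien-12,6-olide, via ten-membered hydroxy ester 27 (not isolated)
Conditions: CrCl2, THF (high dilution), rt; then p-TsOH (cat.), CH2Cl2, rt
Reagents that add atoms: none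
Why: Intramolecular Nozaki–Hiyama–Kishi-type Barbier allylation, in which CrCl2 (divalent chromium) turns the allylic bromide into an allylchromium species that adds through C7 to the C6 aldehyde in a closed six-membered transition state, forming C6–C7 with transposition to the C11=C13 methylene before the γ-hydroxy ester lactonises; C6 and C7 are set together, the trans ring fusion being expected from the antiperiplanar placement of C5 and C8 that the forming ten-membered ring enforces, and the sense relative to C8 from the resident C8 and C10 stereocentres (macrocyclic control).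

Step 18
Reactants: 28 (4Z,6R,7R,8R,10S)-15-[(tert-butyldiphenylsilyl)oxy]-8-[(3-methylbutanoyl)oxy]-1-oxo-3,10-epoxygermacra-2,4,11(13)-trien-12,6-olide
Product: 29 (4Z,6R,7R,8R,10S)-15-hydroxy-8-[(3-methylbutanoyl)oxy]-1-oxo-3,10-epoxygermacra-2,4,11(13)-trien-12,6-olide (CNP0171896.1)
Conditions: HF·pyridine, pyridine, THF, 0 °C to rt
Reagents that add atoms: none
Why: Fluoride-mediated cleavage of the remaining silyl ether under mildly acidic conditions that the α-methylene lactone, the furanone and the isovalerate tolerate.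

Compound list
1 | 2-butyne-1,4-diol | OCC#CCO | starting material
2 | 4-[(tert-butyldiphenylsilyl)oxy]but-2-yn-1-ol | OCC#CCO[Si](c1ccccc1)(c1ccccc1)C(C)(C)C | intermediate
3 | sodium cyclic alkenylalanate (Al on C3 and on the C1 oxygen, two 2-methoxyethoxy ligands) | [Na+].COCCO[Al-]1(OCCOC)OCC=C1CO[Si](c1ccccc1)(c1ccccc1)C(C)(C)C | intermediate
4 | (2Z)-4-[(tert-butyldiphenylsilyl)oxy]-3-iodobut-2-en-1-ol | OC/C=C(\I)CO[Si](c1ccccc1)(c1ccccc1)C(C)(C)C | intermediate
5 | (2Z)-1-[(tert-butyldimethylsilyl)oxy]-4-[(tert-butyldiphenylsilyl)oxy]-3-iodobut-2-ene | CC(C)(C)[Si](C)(C)OC/C=C(\I)CO[Si](c1ccccc1)(c1ccccc1)C(C)(C)C | intermediate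
6 | 2,3-butanedione | CC(=O)C(C)=O | starting material
7 | trimethylsilylacetylene | C#C[Si](C)(C)C | starting material
8 | (3S)-3-hydroxy-3-methyl-5-(trimethylsilyl)pent-4-yn-2-one | C[C@](O)(C#C[Si](C)(C)C)C(C)=O | intermediate
9 | (3S)-3-hydroxy-3-methylpent-4-yn-2-one | C[C@](O)(C#C)C(C)=O | intermediate
10 | (3S,6E)-8-[(tert-butyldimethylsilyl)oxy]-6-{[(tert-butyldiphenylsilyl)oxy]methyl}-3-hydroxy-3-methyloct-6-en-4-yn-2-one | C[C@](O)(C#C/C(CO[Si](c1ccccc1)(c1ccccc1)C(C)(C)C)=C\CO[Si](C)(C)C(C)(C)C)C(C)=O | intermediate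
11 | (3S,6E)-8-[(tert-butyldimethylsilyl)oxy]-6-{[(tert-butyldiphenylsilyl)oxy]methyl}-3-methyl-3-[(trimethylsilyl)oxy]oct-6-en-4-yn-2-one | C[C@](O[Si](C)(C)C)(C#C/C(CO[Si](c1ccccc1)(c1ccccc1)C(C)(C)C)=C\CO[Si](C)(C)C(C)(C)C)C(C)=O | intermediate
12 | 4-methoxybenzyl alcohol | OCc1ccc(OC)cc1 | starting material
13 | methyl 2-(dimethoxyphosphoryl)acrylate | C=C(C(=O)OC)P(=O)(OC)OC | starting material
14 | 2,2-dimethoxyacetaldehyde | COC(OC)C=O | starting material
15 | sodium salt of the carbanion of methyl 2-(dimethoxyphosphoryl)-3-[(4-methoxybenzyl)oxy]propanoate | [Na+].COC(=O)[C-](COCc1ccc(OC)cc1)P(=O)(OC)OC | intermediate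
16 | methyl (2E)-4,4-dimethoxy-2-{[(4-methoxybenzyl)oxy]methyl}but-2-enoate | COC(OC)/C=C(\COCc1ccc(OC)cc1)C(=O)OC | intermediate
17 | methyl (2E)-2-{[(4-methoxybenzyl)oxy]methyl}-4-oxobut-2-enoate | O=C/C=C(\COCc1ccc(OC)cc1)C(=O)OC | intermediate
18 | diisopinocampheylboron enolate of 11 (O-bound boron on C10, terminal CH2 at C9) | C=C(OB([C@@H]1C[C@@H]2C[C@H]([C@H]1C)C2(C)C)[C@@H]1C[C@@H]2C[C@H]([C@H]1C)C2(C)C)[C@@](C)(O[Si](C)(C)C)C#C/C(CO[Si](c1ccccc1)(c1ccccc1)C(C)(C)C)=C\CO[Si](C)(C)C(C)(C)C | intermediate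
19 | methyl (2E,4R,7S,10E)-12-[(tert-butyldimethylsilyl)oxy]-10-{[(tert-butyldiphenylsilyl)oxy]methyl}-4-hydroxy-2-{[(4-methoxybenzyl)oxy]methyl}-7-methyl-6-oxo-7-[(trimethylsilyl)oxy]dodeca-2,10-dien-8-ynoate | C[C@](O[Si](C)(C)C)(C#C/C(CO[Si](c1ccccc1)(c1ccccc1)C(C)(C)C)=C\CO[Si](C)(C)C(C)(C)C)C(=O)C[C@@H](O)/C=C(\COCc1ccc(OC)cc1)C(=O)OC | intermediate
20 | methyl (2E,4R,7S,10E)-12-[(tert-butyldimethylsilyl)oxy]-10-{[(tert-butyldiphenylsilyl)oxy]methyl}-2-{[(4-methoxybenzyl)oxy]methyl}-7-methyl-4-[(3-methylbutanoyl)oxy]-6-oxo-7-[(trimethylsilyl)oxy]dodeca-2,10-dien-8-ynoate | C[C@](O[Si](C)(C)C)(C#C/C(CO[Si](c1ccccc1)(c1ccccc1)C(C)(C)C)=C\CO[Si](C)(C)C(C)(C)C)C(=O)C[C@@H](OC(=O)CC(C)C)/C=C(\COCc1ccc(OC)cc1)C(=O)OC | intermediate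
21 | methyl (2E,4R,7S,10E)-12-[(tert-butyldimethylsilyl)oxy]-10-{[(tert-butyldiphenylsilyl)oxy]methyl}-7-hydroxy-2-{[(4-methoxybenzyl)oxy]methyl}-7-methyl-4-[(3-methylbutanoyl)oxy]-6-oxododeca-2,10-dien-8-ynoate | C[C@](O)(C#C/C(CO[Si](c1ccccc1)(c1ccccc1)C(C)(C)C)=C\CO[Si](C)(C)C(C)(C)C)C(=O)C[C@@H](OC(=O)CC(C)C)/C=C(\COCc1ccc(OC)cc1)C(=O)OC | intermediate
22 | methyl (2E,4R)-5-[(2S)-5-{(2Z)-4-[(tert-butyldimethylsilyl)oxy]-1-[(tert-butyldiphenylsilyl)oxy]but-2-en-2-yl}-2-methyl-3-oxo-2,3-dihydrofuran-2-yl]-2-{[(4-methoxybenzyl)oxy]methyl}-4-[(3-methylbutanoyl)oxy]pent-2-enoate | C[C@@]1(C[C@@H](OC(=O)CC(C)C)/C=C(\COCc2ccc(OC)cc2)C(=O)OC)OC(=CC1=O)/C(CO[Si](c2ccccc2)(c2ccccc2)C(C)(C)C)=C\CO[Si](C)(C)C(C)(C)C | intermediate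
23 | methyl (2E,4R)-5-[(2S)-5-{(2Z)-4-[(tert-butyldimethylsilyl)oxy]-1-[(tert-butyldiphenylsilyl)oxy]but-2-en-2-yl}-2-methyl-3-oxo-2,3-dihydrofuran-2-yl]-2-(hydroxymethyl)-4-[(3-methylbutanoyl)oxy]pent-2-enoate | C[C@@]1(C[C@@H](OC(=O)CC(C)C)/C=C(\CO)C(=O)OC)OC(=CC1=O)/C(CO[Si](c2ccccc2)(c2ccccc2)C(C)(C)C)=C\CO[Si](C)(C)C(C)(C)C | intermediate
24 | methyl (2Z,4R)-2-(bromomethyl)-5-[(2S)-5-{(2Z)-4-[(tert-butyldimethylsilyl)oxy]-1-[(tert-butyldiphenylsilyl)oxy]but-2-en-2-yl}-2-methyl-3-oxo-2,3-dihydrofuran-2-yl]-4-[(3-methylbutanoyl)oxy]pent-2-enoate | C[C@@]1(C[C@@H](OC(=O)CC(C)C)/C=C(\CBr)C(=O)OC)OC(=CC1=O)/C(CO[Si](c2ccccc2)(c2ccccc2)C(C)(C)C)=C\CO[Si](C)(C)C(C)(C)C | intermediate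
25 | methyl (2Z,4R)-2-(bromomethyl)-5-[(2S)-5-{(2Z)-1-[(tert-butyldiphenylsilyl)oxy]-4-hydroxybut-2-en-2-yl}-2-methyl-3-oxo-2,3-dihydrofuran-2-yl]-4-[(3-methylbutanoyl)oxy]pent-2-enoate | C[C@@]1(C[C@@H](OC(=O)CC(C)C)/C=C(\CBr)C(=O)OC)OC(=CC1=O)/C(CO[Si](c2ccccc2)(c2ccccc2)C(C)(C)C)=C\CO | intermediate
26 | methyl (2Z,4R)-2-(bromomethyl)-5-[(2S)-5-{(2Z)-1-[(tert-butyldiphenylsilyl)oxy]-4-oxobut-2-en-2-yl}-2-methyl-3-oxo-2,3-dihydrofuran-2-yl]-4-[(3-methylbutanoyl)oxy]pent-2-enoate | C[C@@]1(C[C@@H](OC(=O)CC(C)C)/C=C(\CBr)C(=O)OC)OC(=CC1=O)/C(CO[Si](c2ccccc2)(c2ccccc2)C(C)(C)C)=C\C=O | intermediate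
27 | methyl (4Z,6R,7S,8R,10S)-15-[(tert-butyldiphenylsilyl)oxy]-6-hydroxy-8-[(3-methylbutanoyl)oxy]-1-oxo-3,10-epoxygermacra-2,4,11(13)-trien-12-oate (same spatial arrangement at C7 as in 28; the descriptor changes with the priorities) | C=C(C(=O)OC)[C@@H]1[C@H](OC(=O)CC(C)C)C[C@]2(C)OC(=CC2=O)/C(CO[Si](c3ccccc3)(c3ccccc3)C(C)(C)C)=C\[C@H]1O | intermediate
28 | (4Z,6R,7R,8R,10S)-15-[(tert-butyldiphenylsilyl)oxy]-8-[(3-methylbutanoyl)oxy]-1-oxo-3,10-epoxygermacra-2,4,11(13)-trien-12,6-olide | C=C1C(=O)O[C@@H]2/C=C(/CO[Si](c4ccccc4)(c4ccccc4)C(C)(C)C)C3=CC(=O)[C@](C)(C[C@@H](OC(=O)CC(C)C)[C@@H]12)O3 | intermediate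
29 | (4Z,6R,7R,8R,10S)-15-hydroxy-8-[(3-methylbutanoyl)oxy]-1-oxo-3,10-epoxygermacra-2,4,11(13)-trien-12,6-olide (CNP0171896.1) | C=C1C(=O)O[C@@H]2/C=C(/CO)C3=CC(=O)[C@](C)(C[C@@H](OC(=O)CC(C)C)[C@@H]12)O3 | target

Total step count: 18.
Longest linear sequence: 14 steps (steps 1–3, 6, 7 and 10–18, from 1).

Steps most likely to fail

1. Step 4 (proposed new method). The catalyst may discriminate poorly between the faces of the small, symmetrical diketone, or base-promoted self-condensation of 6 may outrun acetylide addition. The fallback uses known chemistry and sets out from 7: the same zinc/amino alcohol system, with the ligand enantiomer that leads to the (2S)-adduct, is applied to methyl pyruvate, an α-keto ester of the established substrate class, to give methyl (2S)-2-hydroxy-2-methyl-4-(trimethylsilyl)but-3-ynoate F1. MeNHOMe·HCl with i-PrMgCl (THF, −20 °C) converts this ester into the Weinreb amide (2S)-2-hydroxy-N-methoxy-N,2-dimethyl-4-(trimethylsilyl)but-3-ynamide F2, and MeMgBr (THF, 0 °C) then gives the methyl ketone, rejoining the route at 8.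

2. Step 12 (key step). A competing oxygen may attack the activated alkyne, the Lewis acid may cleave a silyl or PMB ether, or the isovalerate may be lost by β-elimination from the β-acyloxy ketone before the ring closes. The fallback sets out from 21 and triggers the cyclisation/1,2-shift with an iodonium source instead of a π-acid (N-iodosuccinimide, CH2Cl2, rt), a known variant for 2-hydroxy-2-alkynyl ketones, which should give the C2-iodo furanone (the 4-iodofuran-3(2H)-one analogue of 22) F3. Hydrodeiodination with Bu3SnH and Pd(PPh3)4 (zerovalent palladium, THF, rt) returns to the route at 22.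

3. Step 17. Intermolecular coupling or simple reduction of the allylic bromide may replace ring closure, the (Z)-enal may isomerise before addition, or the ring may close through the wrong face at C6/C7. The fallback sets out from 24 and replaces the reductive metal-mediated closure by an allylboration: palladium-catalysed borylation (Pd2(dba)3, B2pin2, KOAc, toluene) gives the pinacol allylboronate F4, CSA in MeOH (0 °C) frees the C6 alcohol F5, and Dess–Martin oxidation gives the aldehyde F6. This aldehyde closes the ring by intramolecular allylboration through a closed boron transition state (thermal, or catalysed by Sc(OTf)3); acid work-up lactonises the adduct and the route is rejoined at 28.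

Further compounds
F1 | step 4 | methyl (2S)-2-hydroxy-2-methyl-4-(trimethylsilyl)but-3-ynoate | C[C@](O)(C#C[Si](C)(C)C)C(=O)OC
F2 | step 4 | (2S)-2-hydroxy-N-methoxy-N,2-dimethyl-4-(trimethylsilyl)but-3-ynamide | C[C@](O)(C#C[Si](C)(C)C)C(=O)N(C)OC
F3 | step 12 | methyl (2E,4R)-5-[(2S)-5-{(2Z)-4-[(tert-butyldimethylsilyl)oxy]-1-[(tert-butyldiphenylsilyl)oxy]but-2-en-2-yl}-4-iodo-2-methyl-3-oxo-2,3-dihydrofuran-2-yl]-2-{[(4-methoxybenzyl)oxy]methyl}-4-[(3-methylbutanoyl)oxy]pent-2-enoate | C[C@@]1(C[C@@H](OC(=O)CC(C)C)/C=C(\COCc2ccc(OC)cc2)C(=O)OC)OC(=C(I)C1=O)/C(CO[Si](c2ccccc2)(c2ccccc2)C(C)(C)C)=C\CO[Si](C)(C)C(C)(C)C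
F4 | step 17 | methyl (2E,4R)-5-[(2S)-5-{(2Z)-4-[(tert-butyldimethylsilyl)oxy]-1-[(tert-butyldiphenylsilyl)oxy]but-2-en-2-yl}-2-methyl-3-oxo-2,3-dihydrofuran-2-yl]-4-[(3-methylbutanoyl)oxy]-2-[(4,4,5,5-tetramethyl-1,3,2-dioxaborolan-2-yl)methyl]pent-2-enoate | C[C@@]1(C[C@@H](OC(=O)CC(C)C)/C=C(\CB2OC(C)(C)C(C)(C)O2)C(=O)OC)OC(=CC1=O)/C(CO[Si](c2ccccc2)(c2ccccc2)C(C)(C)C)=C\CO[Si](C)(C)C(C)(C)C
F5 | step 17 | methyl (2E,4R)-5-[(2S)-5-{(2Z)-1-[(tert-butyldiphenylsilyl)oxy]-4-hydroxybut-2-en-2-yl}-2-methyl-3-oxo-2,3-dihydrofuran-2-yl]-4-[(3-methylbutanoyl)oxy]-2-[(4,4,5,5-tetramethyl-1,3,2-dioxaborolan-2-yl)methyl]pent-2-enoate | C[C@@]1(C[C@@H](OC(=O)CC(C)C)/C=C(\CB2OC(C)(C)C(C)(C)O2)C(=O)OC)OC(=CC1=O)/C(CO[Si](c2ccccc2)(c2ccccc2)C(C)(C)C)=C\CO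
F6 | step 17 | methyl (2E,4R)-5-[(2S)-5-{(2Z)-1-[(tert-butyldiphenylsilyl)oxy]-4-oxobut-2-en-2-yl}-2-methyl-3-oxo-2,3-dihydrofuran-2-yl]-4-[(3-methylbutanoyl)oxy]-2-[(4,4,5,5-tetramethyl-1,3,2-dioxaborolan-2-yl)methyl]pent-2-enoate | C[C@@]1(C[C@@H](OC(=O)CC(C)C)/C=C(\CB2OC(C)(C)C(C)(C)O2)C(=O)OC)OC(=CC1=O)/C(CO[Si](c2ccccc2)(c2ccccc2)C(C)(C)C)=C\C=O
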